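**Retrosynthetic overview**

1. Numbering: benzene ring A (C4a–C8a), pyran ring B (O1, C2, C3=C4), side chain C1'–C33' on C2. The chain is cut between C2' (CH2) and C3' (olefinic CH): a C15 propanoic acid, whose carboxyl carbon leaves as CO2, and a C39 (E)-1-iodo-2-methyl-octaene are joined by nickel-electrocatalytic decarboxylative alkenylation, a reductive union of two electrophilic carbons.
2. Enabling feature: the quaternary C2 of ring B holds the chain through the saturated C1'–C2' spacer, and C3' bears H. A primary radical at C2' is γ to O1 (no β-C–O scission), can reach C3=C4 only by 4-exo or 5-endo closure, and C3' maps onto the iodine-bearing carbon of a carboalumination-derived iodoalkene.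
3. Acid fragment: C2, its methyl, C3, C4, C1', C2' and the carboxyl carbon are C3, 3-CH3, C2, C1, C4, C5 and C6 of (R)-linalool, whose C3–O bond is never broken. Ring A comes from 2,3-dimethylhydroquinone; ring B is closed first as a chroman by intramolecular Pd C–O coupling (O1–C8a), then C3=C4 is introduced with DDQ.
4. Iodide fragment: farnesyl bromide plus silylpropyne, terminal allylic oxidation and bromination, sulfone coupling with a geranylgeranyl sulfone, desulfonylation, desilylation, methylalumination–iodination.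
5. Last step: removal of the phenol pivalate.

Key step: step 18

Assumption: commercial (R)-(−)-linalool is taken to be enantiomerically pure (its C3 becomes C2 of the target with the C–O bond intact); all 2H-chromenes are kept at or below 80 °C and away from light, because thermal or photochemical electrocyclic opening of ring B would racemise C2.

**Route**

Step 1
Reactants: 1 2,3-dimethylhydroquinone
Product: 2 4-hydroxy-2,3-dimethylphenyl pivalate
Conditions: PivCl (0.9 equiv), pyridine, CH2Cl2, −20 to 0 °C; diester and unreacted 1 separated and recycled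
Reagents that add atoms: pivaloyl chloride, CC(C)(C)C(=O)Cl
Why: Acylation of a phenol by an acid chloride (esterification); the diol is C2-symmetric so either hydroxyl gives the same mono-ester, and the sub-stoichiometric bulky acyl chloride limits the second acylation.

Step 2
Reactants: 2 4-hydroxy-2,3-dimethylphenyl pivalate
Product: 3 4-hydroxy-5-iodo-2,3-dimethylphenyl pivalate
Conditions: N-iodosuccinimide (1.05 equiv), p-TsOH (10 mol %), MeCN, 0 °C to rt
Reagents that add atoms: N-iodosuccinimide, O=C1CCC(=O)N1I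
Why: Electrophilic aromatic iodination; the free hydroxyl directs to its only open ortho position (the later C4a), the other ring CH being ortho only to the weakly donating ester.

Step 3
Reactants: 3 4-hydroxy-5-iodo-2,3-dimethylphenyl pivalate
Product: 4 5-iodo-2,3-dimethyl-4-[(trifluoromethylsulfonyl)oxy]phenyl pivalate
Conditions: Tf2O (1.2 equiv), pyridine, CH2Cl2, 0 °C
Reagents that add atoms: trifluoromethanesulfonic anhydride, O=S(=O)(OS(=O)(=O)C(F)(F)F)C(F)(F)F
Why: O-Sulfonylation of the phenol turns the oxygen-bearing ring carbon (the later C8a) into a cross-coupling site while the iodide remains the more reactive one.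

Step 4
Reactants: 5 (R)-linalool; 4 5-iodo-2,3-dimethyl-4-[(trifluoromethylsulfonyl)oxy]phenyl pivalate
Product: 7 5-[(3R)-3-hydroxy-3,7-dimethyloct-6-en-1-yl]-2,3-dimethyl-4-[(trifluoromethylsulfonyl)oxy]phenyl pivalate, via alkylborane 6 (not isolated)
Conditions: 9-BBN (2.2 equiv B–H), THF, 0 °C to rt; then 4 (1.05 equiv), PdCl2(dppf) (5 mol %), aq. K3PO4, DMF, 50 °C
Reagents that add atoms: none
Why: Anti-Markovnikov hydroboration of the only monosubstituted olefin by 9-BBN (the trisubstituted olefin is far slower) followed by B-alkyl Suzuki–Miyaura coupling, in which oxidative addition to C–I is much faster than to C–OTf; the carbinol stereocentre of 5 is not touched (its descriptor in 6 changes only formally).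

Step 5
Reactants: 7 5-[(3R)-3-hydroxy-3,7-dimethyloct-6-en-1-yl]-2,3-dimethyl-4-[(trifluoromethylsulfonyl)oxy]phenyl pivalate
Product: 8 (2R)-2,7,8-trimethyl-2-(4-methylpent-3-en-1-yl)chroman-6-yl pivalate
Conditions: Pd(OAc)2 (5 mol %), 2-(di-tert-butylphosphino)-1,1'-binaphthyl (6 mol %), Cs2CO3 (1.5 equiv), toluene, 80 °C
Reagents that add atoms: none
Why: Palladium-catalysed intramolecular C–O coupling of an aryl triflate with a tertiary alkoxide (Buchwald–Hartwig etherification; six-membered ring B closed at O1–C8a, no β-hydrogen on the alkoxide carbon), so the aryl C–O bond is the one formed and the carbinol C–O bond with its configuration, now C2, is retained.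

Step 6
Reactants: 8 (2R)-2,7,8-trimethyl-2-(4-methylpent-3-en-1-yl)chroman-6-yl pivalate
Product: 10 (2S)-2,7,8-trimethyl-2-(3-oxopropyl)chroman-6-yl pivalate, via diol 9 (not isolated)
Conditions: OsO4 (2 mol %), NaIO4 (4 equiv), 2,6-lutidine, dioxane/H2O 3:1, rt
Reagents that add atoms: osmium tetroxide, O=[Os](=O)(=O)=O (catalytic oxygen carrier); sodium periodate, [Na+].[O-]I(=O)(=O)=O (terminal source of the oxygen atom)
Why: Lemieux–Johnson cleavage; OsO4 dihydroxylates the only olefin and periodate cleaves the diol to the aldehyde and acetone, the arene, ester and ether being inert (the descriptor at C2 changes only formally).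

Step 7
Reactants: 10 (2S)-2,7,8-trimethyl-2-(3-oxopropyl)chroman-6-yl pivalate
Product: 11 3-[(2S)-6-(pivaloyloxy)-2,7,8-trimethylchroman-2-yl]propanoic acid
Conditions: NaClO2, NaH2PO4, 2-methyl-2-butene, t-BuOH/H2O, 0 °C to rt
Reagents that add atoms: sodium chlorite, [Na+].[O-]Cl=O
Why: Pinnick oxidation of the aldehyde to the acid, with 2-methyl-2-butene trapping hypochlorous acid so that the electron-rich ring A is not chlorinated.

Step 8
Reactants: 11 3-[(2S)-6-(pivaloyloxy)-2,7,8-trimethylchroman-2-yl]propanoic acid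
Product: 12 3-[(2R)-6-(pivaloyloxy)-2,7,8-trimethyl-2H-chromen-2-yl]propanoic acid
Conditions: DDQ (1.5 equiv), benzene, 80 °C, dark
Reagents that add atoms: none
Why: DDQ dehydrogenation of a chroman to a 2H-chromene: hydride abstraction from benzylic C4 (cation stabilised by O1 through ring A) and loss of the C3 proton, C2 being quaternary so that no further oxidation to a benzopyrylium ion is possible; C2 is not involved, and heat and light are limited because electrocyclic opening of ring B would racemise it.

Step 9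
Reactants: 12 3-[(2R)-6-(pivaloyloxy)-2,7,8-trimethyl-2H-chromen-2-yl]propanoic acid
Product: 13 1,3-dioxoisoindolin-2-yl 3-[(2R)-6-(pivaloyloxy)-2,7,8-trimethyl-2H-chromen-2-yl]propanoate
Conditions: N-hydroxyphthalimide (1.1 equiv), N,N'-diisopropylcarbodiimide (1.1 equiv), DMAP (10 mol %), CH2Cl2, rt, dark
Reagents that add atoms: N-hydroxyphthalimide, O=C1c2ccccc2C(=O)N1O
Why: Carbodiimide esterification (Steglich type) of the acid with N-hydroxyphthalimide gives the redox-active ester under neutral conditions at room temperature.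

Step 10
Reactants: 14 (2E,6E)-farnesyl bromide; 15 1-(trimethylsilyl)propyne
Product: 17 trimethyl[(5E,9E)-6,10,14-trimethylpentadeca-5,9,13-trien-1-yn-1-yl]silane, via lithiated silylpropyne 16 (not isolated)
Conditions: 15, n-BuLi, THF, −78 to −20 °C; then 14, −78 °C to rt
Reagents that add atoms: none
Why: Propargylic lithiation of the silylpropyne and SN2 alkylation by the primary allylic bromide at the propargylic carbon, a standard three-carbon homologation of prenyl halides that leaves the (E) olefins untouched.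

Step 11
Reactants: 17 trimethyl[(5E,9E)-6,10,14-trimethylpentadeca-5,9,13-trien-1-yn-1-yl]silane
Product: 18 (2E,6E,10E)-2,6,10-trimethyl-15-(trimethylsilyl)pentadeca-2,6,10-trien-14-yn-1-ol
Conditions: SeO2 (10 mol %), salicylic acid (10 mol %), t-BuOOH, CH2Cl2, 0 °C to rt, stopped at partial conversion
Reagents that add atoms: tert-butyl hydroperoxide, CC(C)(C)OO (terminal source of the oxygen atom); selenium dioxide, O=[Se]=O (catalytic oxygen carrier)
Why: Catalytic SeO2/t-BuOOH allylic oxidation (ene reaction then [2,3]-sigmatropic shift), which is selective for the (E)-methyl of the terminal isopropylidene group of polyprenyl chains and gives the (E)-allylic alcohol.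

Step 12
Reactants: 18 (2E,6E,10E)-2,6,10-trimethyl-15-(trimethylsilyl)pentadeca-2,6,10-trien-14-yn-1-ol
Product: 19 [(5E,9E,13E)-15-bromo-6,10,14-trimethylpentadeca-5,9,13-trien-1-yn-1-yl]trimethylsilane
Conditions: CBr4, PPh3, CH2Cl2, −20 to 0 °C
Reagents that add atoms: carbon tetrabromide, BrC(Br)(Br)Br
Why: Appel bromination of the primary allylic alcohol at low temperature, an SN2 process without allylic transposition or loss of (E) geometry.

Step 13
Reactants: 20 (2E,6E,10E)-geranylgeraniol
Product: 22 {[(2E,6E,10E)-3,7,11,15-tetramethylhexadeca-2,6,10,14-tetraen-1-yl]sulfonyl}benzene, via geranylgeranyl bromide 21 (not isolated)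
Conditions: PBr3 (0.4 equiv), Et2O, −10 °C; crude bromide, then PhSO2Na, DMF, rt
Reagents that add atoms: sodium benzenesulfinate, [Na+].[O-]S(=O)c1ccccc1
Why: Conversion of the allylic alcohol into the bromide with PBr3 and S-alkylation of sodium benzenesulfinate (SN2) give the allylic sulfone with the 2,3-(E) geometry intact.

Step 14
Reactants: 22 geranylgeranyl phenyl sulfone; 19 [(5E,9E,13E)-15-bromo-6,10,14-trimethylpentadeca-5,9,13-trien-1-yn-1-yl]trimethylsilane
Product: 24 trimethyl[(5E,9E,13E,17E,21E,25E)-6,10,14,18,22,26,30-heptamethyl-16-(phenylsulfonyl)hentriaconta-5,9,13,17,21,25,29-heptaen-1-yn-1-yl]silane, via lithiated sulfone 23 (not isolated)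
Conditions: 22, n-BuLi, THF/DMPU, −78 °C; then 19, −78 to −20 °C
Reagents that add atoms: none
Why: Alkylation of the α-sulfonyl allylic carbanion by the allylic bromide (sulfone-based prenyl chain coupling, Julia-type alkylation) forms the head-to-tail CH2–CH bond at the α carbon with all olefin geometries kept; the new sulfonyl-bearing stereocentre is racemic and is removed in the next step.

Step 15
Reactants: 24 trimethyl[(5E,9E,13E,17E,21E,25E)-6,10,14,18,22,26,30-heptamethyl-16-(phenylsulfonyl)hentriaconta-5,9,13,17,21,25,29-heptaen-1-yn-1-yl]silane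
Product: 25 trimethyl[(5E,9E,13E,17E,21E,25E)-6,10,14,18,22,26,30-heptamethylhentriaconta-5,9,13,17,21,25,29-heptaen-1-yn-1-yl]silane
Conditions: PdCl2(dppp) (5 mol %), LiBHEt3, THF, 0 °C
Reagents that add atoms: none
Why: Palladium-catalysed reductive desulfonylation of the allylic sulfone with LiBHEt3, in which hydride is delivered to the less substituted allyl terminus so that the trisubstituted (E) olefin stays in place.

Step 16
Reactants: 25 trimethyl[(5E,9E,13E,17E,21E,25E)-6,10,14,18,22,26,30-heptamethylhentriaconta-5,9,13,17,21,25,29-heptaen-1-yn-1-yl]silane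
Product: 26 (5E,9E,13E,17E,21E,25E)-6,10,14,18,22,26,30-heptamethylhentriaconta-5,9,13,17,21,25,29-heptaen-1-yne
Conditions: K2CO3, MeOH/THF, rt
Reagents that add atoms: none
Why: Base-catalysed protiodesilylation of the alkynylsilane in methanol.

Step 17
Reactants: 26 (5E,9E,13E,17E,21E,25E)-6,10,14,18,22,26,30-heptamethylhentriaconta-5,9,13,17,21,25,29-heptaen-1-yne
Product: 28 (1E,5E,9E,13E,17E,21E,25E)-1-iodo-2,6,10,14,18,22,26,30-octamethylhentriaconta-1,5,9,13,17,21,25,29-octaene, via alkenylalane 27 (not isolated)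
Conditions: AlMe3, Cp2ZrCl2 (20 mol %), CH2Cl2, 0 °C to rt; then I2, THF, −30 to 0 °C
Reagents that add atoms: trimethylaluminium, C[Al](C)C; iodine, II
Why: Negishi zirconium-catalysed carboalumination adds methyl and aluminium syn across the terminal alkyne with aluminium on the terminal carbon, and iodinolysis of the C–Al bond with retention fixes the (E)-1-iodo-2-methylalkene.

Step 18
Reactants: 13 1,3-dioxoisoindolin-2-yl 3-[(2R)-6-(pivaloyloxy)-2,7,8-trimethyl-2H-chromen-2-yl]propanoate; 28 (1E,5E,9E,13E,17E,21E,25E)-1-iodo-2,6,10,14,18,22,26,30-octamethylhentriaconta-1,5,9,13,17,21,25,29-octaene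
Product: 30 (2R)-2,7,8-trimethyl-2-[(3E,7E,11E,15E,19E,23E,27E)-4,8,12,16,20,24,28,32-octamethyltritriaconta-3,7,11,15,19,23,27,31-octaen-1-yl]-2H-chromen-6-yl pivalate, via primary alkyl radical 29 (not isolated)
Conditions: 13 (1.5 equiv), NiCl2·6H2O (10 mol %), 2,2'-bipyridine (10 mol %), AgNO3 (0.3 equiv), LiCl, DMF/THF, Mg anode, reticulated vitreous carbon cathode, constant current, rt, dark
Reagents that add atoms: none
Why: Cathodic reduction turns the NiCl2–bipyridine precatalyst into low-valent nickel, which inserts into the C–I bond of 28 with retention of the (E) geometry, while single-electron reduction of the phthalimide ester of 13 expels phthalimide anion and CO2 and leaves the primary radical 29; the alkenylnickel species captures 29 and reductive elimination forms the CH2–CH= bond, the silver deposited on the cathode from AgNO3 keeping the nickel cycle at the electrode and the Mg anode supplying the electrons. The closest known reaction type is the nickel-electrocatalytic decarboxylative alkenylation of N-hydroxyphthalimide esters by alkenyl halides on silver-coated cathodes, established for joining primary alkyl esters to carboalumination-derived (E)-iodoalkenes in polyene terpenoid assembly, that is the same bond type and substrate class. No ring is closed and no stereocentre is created: C2 is two saturated carbons away from the radical and is carried through unchanged, and the seven preformed (E) olefins of 28 are spectators of a reaction that touches only the sp2 C–I bond. The step needs cross- over homo-coupling (secured by the different activation modes of the two electrophiles, oxidative addition for the iodide and electron transfer for the ester), retention of olefin geometry (secured by stereoretentive two-electron steps at the sp2 carbon), and a radical that survives until capture: 29 is primary and unhindered, is γ and not β to O1 so it cannot eject the ring oxygen, and reaches C3=C4 only through 4-exo or 5-endo closures. The aryl pivalate, the C3=C4 bond and the trisubstituted olefins are not reduced at the potential of the nickel–bipyridine couple, and the cell is run at room temperature in the dark so that C2 of the 2H-chromene is not put at risk.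

Step 19
Reactants: 30 (2R)-2,7,8-trimethyl-2-[(3E,7E,11E,15E,19E,23E,27E)-4,8,12,16,20,24,28,32-octamethyltritriaconta-3,7,11,15,19,23,27,31-octaen-1-yl]-2H-chromen-6-yl pivalate
Product: 31 plastochromenol-8
Conditions: K2CO3 (0.5 equiv), MeOH/THF 1:1, degassed, rt to 35 °C, argon, dark; aq. NH4Cl
Reagents that add atoms: none
Why: Base-catalysed transesterification of the aryl pivalate with methanol under oxygen-free conditions near room temperature leaves the polyene, ring B and C2 untouched and releases the phenol.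

**Compound list**

1 | 2,3-dimethylhydroquinone (2,3-dimethylbenzene-1,4-diol) | Cc1c(C)c(O)ccc1O | starting material
2 | 4-hydroxy-2,3-dimethylphenyl pivalate | CC(C)(C)C(=O)Oc1ccc(O)c(C)c1C | intermediate
3 | 4-hydroxy-5-iodo-2,3-dimethylphenyl pivalate | CC(C)(C)C(=O)Oc1cc(I)c(O)c(C)c1C | intermediate
4 | 5-iodo-2,3-dimethyl-4-[(trifluoromethylsulfonyl)oxy]phenyl pivalate | CC(C)(C)C(=O)Oc1cc(I)c(OS(=O)(=O)C(F)(F)F)c(C)c1C | intermediate
5 | (R)-linalool, (3R)-3,7-dimethylocta-1,6-dien-3-ol | C=C[C@](C)(O)CCC=C(C)C | starting material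
6 | 9-[(3S)-3-hydroxy-3,7-dimethyloct-6-en-1-yl]-9-borabicyclo[3.3.1]nonane (alkylborane, drawn with free OH) | CC(C)=CCC[C@@](C)(O)CCB1C2CCCC1CCC2 | intermediate
7 | 5-[(3R)-3-hydroxy-3,7-dimethyloct-6-en-1-yl]-2,3-dimethyl-4-[(trifluoromethylsulfonyl)oxy]phenyl pivalate | CC(C)=CCC[C@@](C)(O)CCc1cc(OC(=O)C(C)(C)C)c(C)c(C)c1OS(=O)(=O)C(F)(F)F | intermediate
8 | (2R)-2,7,8-trimethyl-2-(4-methylpent-3-en-1-yl)chroman-6-yl pivalate | CC(C)=CCC[C@]1(C)CCc2cc(OC(=O)C(C)(C)C)c(C)c(C)c2O1 | intermediate
9 | (2S)-2-(3,4-dihydroxy-4-methylpentyl)-2,7,8-trimethylchroman-6-yl pivalate (both epimers at the secondary carbinol) | CC(C)(O)C(O)CC[C@]1(C)CCc2cc(OC(=O)C(C)(C)C)c(C)c(C)c2O1 | intermediate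
10 | (2S)-2,7,8-trimethyl-2-(3-oxopropyl)chroman-6-yl pivalate | O=CCC[C@]1(C)CCc2cc(OC(=O)C(C)(C)C)c(C)c(C)c2O1 | intermediate
11 | 3-[(2S)-6-(pivaloyloxy)-2,7,8-trimethylchroman-2-yl]propanoic acid | OC(=O)CC[C@]1(C)CCc2cc(OC(=O)C(C)(C)C)c(C)c(C)c2O1 | intermediate
12 | 3-[(2R)-6-(pivaloyloxy)-2,7,8-trimethyl-2H-chromen-2-yl]propanoic acid | OC(=O)CC[C@]1(C)C=Cc2cc(OC(=O)C(C)(C)C)c(C)c(C)c2O1 | intermediate
13 | 1,3-dioxoisoindolin-2-yl 3-[(2R)-6-(pivaloyloxy)-2,7,8-trimethyl-2H-chromen-2-yl]propanoate (redox-active ester) | O=C(CC[C@]1(C)C=Cc2cc(OC(=O)C(C)(C)C)c(C)c(C)c2O1)ON1C(=O)c2ccccc2C1=O | intermediate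
14 | (2E,6E)-farnesyl bromide | CC(C)=CCC/C(C)=C/CC/C(C)=C/CBr | starting material
15 | 1-(trimethylsilyl)propyne | CC#C[Si](C)(C)C | starting material
16 | 3-lithio-1-(trimethylsilyl)propyne | [Li]CC#C[Si](C)(C)C | intermediate
17 | trimethyl[(5E,9E)-6,10,14-trimethylpentadeca-5,9,13-trien-1-yn-1-yl]silane | CC(C)=CCC/C(C)=C/CC/C(C)=C/CCC#C[Si](C)(C)C | intermediate
18 | (2E,6E,10E)-2,6,10-trimethyl-15-(trimethylsilyl)pentadeca-2,6,10-trien-14-yn-1-ol | OC/C(C)=C/CC/C(C)=C/CC/C(C)=C/CCC#C[Si](C)(C)C | intermediate
19 | [(5E,9E,13E)-15-bromo-6,10,14-trimethylpentadeca-5,9,13-trien-1-yn-1-yl]trimethylsilane | BrC/C(C)=C/CC/C(C)=C/CC/C(C)=C/CCC#C[Si](C)(C)C | intermediate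
20 | (2E,6E,10E)-geranylgeraniol | CC(C)=CCC/C(C)=C/CC/C(C)=C/CC/C(C)=C/CO | starting material
21 | (2E,6E,10E)-geranylgeranyl bromide | CC(C)=CCC/C(C)=C/CC/C(C)=C/CC/C(C)=C/CBr | intermediate
22 | {[(2E,6E,10E)-3,7,11,15-tetramethylhexadeca-2,6,10,14-tetraen-1-yl]sulfonyl}benzene (geranylgeranyl phenyl sulfone) | CC(C)=CCC/C(C)=C/CC/C(C)=C/CC/C(C)=C/CS(=O)(=O)c1ccccc1 | intermediate
23 | α-lithiated geranylgeranyl phenyl sulfone | CC(C)=CCC/C(C)=C/CC/C(C)=C/CC/C(C)=C/C([Li])S(=O)(=O)c1ccccc1 | intermediate
24 | trimethyl[(5E,9E,13E,17E,21E,25E)-6,10,14,18,22,26,30-heptamethyl-16-(phenylsulfonyl)hentriaconta-5,9,13,17,21,25,29-heptaen-1-yn-1-yl]silane (racemic at C16) | CC(C)=CCC/C(C)=C/CC/C(C)=C/CC/C(C)=C/C(C/C(C)=C/CC/C(C)=C/CC/C(C)=C/CCC#C[Si](C)(C)C)S(=O)(=O)c1ccccc1 | intermediate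
25 | trimethyl[(5E,9E,13E,17E,21E,25E)-6,10,14,18,22,26,30-heptamethylhentriaconta-5,9,13,17,21,25,29-heptaen-1-yn-1-yl]silane | CC(C)=CCC/C(C)=C/CC/C(C)=C/CC/C(C)=C/CC/C(C)=C/CC/C(C)=C/CC/C(C)=C/CCC#C[Si](C)(C)C | intermediate
26 | (5E,9E,13E,17E,21E,25E)-6,10,14,18,22,26,30-heptamethylhentriaconta-5,9,13,17,21,25,29-heptaen-1-yne | CC(C)=CCC/C(C)=C/CC/C(C)=C/CC/C(C)=C/CC/C(C)=C/CC/C(C)=C/CC/C(C)=C/CCC#C | intermediate
27 | dimethyl[(1E,5E,9E,13E,17E,21E,25E)-2,6,10,14,18,22,26,30-octamethylhentriaconta-1,5,9,13,17,21,25,29-octaen-1-yl]alane | CC(C)=CCC/C(C)=C/CC/C(C)=C/CC/C(C)=C/CC/C(C)=C/CC/C(C)=C/CC/C(C)=C/CC/C(C)=C/[Al](C)C | intermediate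
28 | (1E,5E,9E,13E,17E,21E,25E)-1-iodo-2,6,10,14,18,22,26,30-octamethylhentriaconta-1,5,9,13,17,21,25,29-octaene | CC(C)=CCC/C(C)=C/CC/C(C)=C/CC/C(C)=C/CC/C(C)=C/CC/C(C)=C/CC/C(C)=C/CC/C(C)=C/I | intermediate
29 | 2-[(2R)-6-(pivaloyloxy)-2,7,8-trimethyl-2H-chromen-2-yl]ethyl radical | [CH2]C[C@]1(C)C=Cc2cc(OC(=O)C(C)(C)C)c(C)c(C)c2O1 | intermediate
30 | (2R)-2,7,8-trimethyl-2-[(3E,7E,11E,15E,19E,23E,27E)-4,8,12,16,20,24,28,32-octamethyltritriaconta-3,7,11,15,19,23,27,31-octaen-1-yl]-2H-chromen-6-yl pivalate | CC(C)=CCC/C(C)=C/CC/C(C)=C/CC/C(C)=C/CC/C(C)=C/CC/C(C)=C/CC/C(C)=C/CC/C(C)=C/CC[C@]1(C)C=Cc2cc(OC(=O)C(C)(C)C)c(C)c(C)c2O1 | intermediate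
31 | plastochromenol-8, (2R)-2,7,8-trimethyl-2-[(3E,7E,11E,15E,19E,23E,27E)-4,8,12,16,20,24,28,32-octamethyltritriaconta-3,7,11,15,19,23,27,31-octaen-1-yl]-2H-chromen-6-ol | CC(C)=CCC/C(C)=C/CC/C(C)=C/CC/C(C)=C/CC/C(C)=C/CC/C(C)=C/CC/C(C)=C/CC/C(C)=C/CC[C@]1(C)C=Cc2cc(O)c(C)c(C)c2O1 | target

**Step count and risks**

Total steps: 19. Longest linear sequence: 11 steps (steps 1–9, 18 and 19).

Steps most likely to fail:

1. Step 18. The radical may be reduced or abstract hydrogen before it is captured, the iodoalkene may homocouple, and the very lipophilic iodide may be poorly soluble in the polar electrolyte. The fallback sets out from 28 and 13 and comes back at 30; it replaces the electroreductive union of two electrophiles by a nucleophile–electrophile coupling without current. Iodide 28 is treated with t-BuLi (2 equiv, Et2O, −78 °C) to give the (E)-alkenyllithium F1, which is transmetalated with ZnCl2 to the (E)-alkenylzinc chloride F2. F2 is coupled with ester 13 under NiCl2(dme)/2,2'-bipyridine in THF/DMF at rt (thermal nickel-catalysed decarboxylative alkenylation), which should give 30 with the same retention of geometry.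

2. Step 8. Hydride abstraction may occur at the aryl methyl groups in competition with C4, and the product may partly racemise at C2 by thermal electrocyclic ring opening during the heating. The fallback sets out from 11 and comes back at 12, introducing C3=C4 stepwise at or below room temperature. Benzylic oxidation of 11 with CrO3 (5 mol %)/t-BuOOH in CH2Cl2 at rt should give 3-[(2R)-4-oxo-6-(pivaloyloxy)-2,7,8-trimethylchroman-2-yl]propanoic acid F3. Reduction with NaBH4 in MeOH at 0 °C gives the 4-hydroxychroman acid F4, and acid-catalysed dehydration (p-TsOH, CH2Cl2, rt, dark) gives 12.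

3. Step 5. The alkoxide may cleave the triflate at sulfur (loss of the leaving group), and oxidative addition at the doubly ortho-substituted carbon may be slow. The fallback sets out from 1 and comes back at 11; it builds ring B by forming the C2–O1 bond without stereocontrol and then separates the enantiomers. Diol 1 is condensed with commercial 5-methyl-5-vinyldihydrofuran-2(3H)-one (BF3·OEt2, dioxane, reflux; Friedel–Crafts allylation then ring closure) to racemic 3-(6-hydroxy-2,7,8-trimethylchroman-2-yl)propanoic acid F5. Fractional crystallisation with 1-phenylethylamine of the required handedness gives the diastereomerically pure salt of the (S)-acid F6 (the amine enantiomer that makes this salt the less soluble one is assigned by a test crystallisation). Acidification liberates the (S)-acid F7, and pivaloylation (PivCl, pyridine; mixed anhydride hydrolysed on work-up) gives 11.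

**Further compounds**

F1 | step 18 | (1E,5E,9E,13E,17E,21E,25E)-2,6,10,14,18,22,26,30-octamethylhentriaconta-1,5,9,13,17,21,25,29-octaen-1-yllithium | CC(C)=CCC/C(C)=C/CC/C(C)=C/CC/C(C)=C/CC/C(C)=C/CC/C(C)=C/CC/C(C)=C/CC/C(C)=C/[Li]
F2 | step 18 | chloro[(1E,5E,9E,13E,17E,21E,25E)-2,6,10,14,18,22,26,30-octamethylhentriaconta-1,5,9,13,17,21,25,29-octaen-1-yl]zinc | CC(C)=CCC/C(C)=C/CC/C(C)=C/CC/C(C)=C/CC/C(C)=C/CC/C(C)=C/CC/C(C)=C/CC/C(C)=C/[Zn]Cl
F3 | step 8 | 3-[(2R)-4-oxo-6-(pivaloyloxy)-2,7,8-trimethylchroman-2-yl]propanoic acid | OC(=O)CC[C@]1(C)CC(=O)c2cc(OC(=O)C(C)(C)C)c(C)c(C)c2O1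
F4 | step 8 | 3-[(2R)-4-hydroxy-6-(pivaloyloxy)-2,7,8-trimethylchroman-2-yl]propanoic acid (both C4 epimers) | OC(=O)CC[C@]1(C)CC(O)c2cc(OC(=O)C(C)(C)C)c(C)c(C)c2O1
F5 | step 5 | racemic 3-(6-hydroxy-2,7,8-trimethylchroman-2-yl)propanoic acid | OC(=O)CCC1(C)CCc2cc(O)c(C)c(C)c2O1
F6 | step 5 | 1-phenylethylammonium 3-[(2S)-6-hydroxy-2,7,8-trimethylchroman-2-yl]propanoate (amine drawn without its configuration) | CC([NH3+])c1ccccc1.[O-]C(=O)CC[C@]1(C)CCc2cc(O)c(C)c(C)c2O1
F7 | step 5 | 3-[(2S)-6-hydroxy-2,7,8-trimethylchroman-2-yl]propanoic acid | OC(=O)CC[C@]1(C)CCc2cc(O)c(C)c(C)c2O1
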